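Judge this flask by the fraction of side product A in side product A plus target late in a run, a selectivity that the last readings of the two earlier runs give directly.

| flask | substrate | reagent | remark | time |
|---|---|---|---|---|
| south-east | 0.15 M | 1.1 equiv | run made earlier |  |
| north-east | 0.60 M | 1.1 equiv | run made earlier |  |
| flask | 0.30 M | 1.10 equiv |  | 15 d |

| run | time / d | side product A / % | target / % |
|---|---|---|---|
| south-east | 0.625 | 0.7 | 16.8 |
| south-east | 1.67 | 2.5 | 28.5 |
| south-east | 4.00 | 3.5 | 35.9 |
| south-east | 10.0 | 2.8 | 37.6 |
| north-east | 0.625 | 2.8 | 44.1 |
| north-east | 1.67 | 4.0 | 59.7 |
| north-east | 4.00 | 4.0 | 64.2 |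
| north-east | 10.0 | 4.2 | 65.0 |

(readings scatter by 0.3 percentage points)

- share of side product A in side product A plus target at 20 min
- share of side product A in side product A plus target at 10 h
- share of side product A in side product A plus target at 15 d
- which of side product A and target there is more of at 15 d

- the numbers in the tables scatter by 0.3 percentage points (one standard deviation)

First we ask which numbers must be known well. One scatter of 0.3 percentage points on the last south-east reading of side product A moves that run's share by 0.69 points, whereas the same error on its target reading moves it by 0.051 points, so the side product A readings are what we need well. Next comes the charge: from 0.15 M to 0.60 M the last share read goes from 6.93% to 6.07%, a change of 0.86 points. The reagent stands at 1.10 equiv here as in both runs, so we need no correction for it. Time is a weak point, since between 4.00 d and 10.0 d the south-east share read fell by 2 points while the north-east share read rose by 0.2 points; we hold the last shares flat out to 15 d as a judgement. The flask's 0.30 M is twice the south-east charge and half the north-east one, so we take the mean of the two last shares as the end share, 6.50%, which puts target ahead.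

The forecast gives 0.5% at 20 min, 5% at 10 h and 6.5% at 15 d, with target ahead, noting that the late ratio of side product A to target is “nearly independent of concentration”; its end figure equals our reckoning, and its earlier figures are its own.

The flask gives 0.435%, 4.81% and 7.17%, with target ahead at 51.6% against 3.98% of side product A. At 15.0 d the flask holds substrate 0% and side product B 42.6%. Our end share lies 0.67 points below the flask's computed share, and applied to the flask's target it gives 3.59% of side product A.

    substrate + reagent → target (k = 0.00163 L mol⁻¹ min⁻¹)
    substrate + intermediate C → side product C (k = 8.85 × 10⁻⁴ L mol⁻¹ min⁻¹)
    reagent + intermediate A ⇌ intermediate B (K = 4.50 L mol⁻¹, k = 1.02 × 10⁻⁴ L mol⁻¹ min⁻¹)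
    intermediate A ⇌ intermediate C (K = 2.09, k = 0.0103 min⁻¹)
    substrate ⇌ intermediate A (K = 2.10, k = 3.69 × 10⁻⁴ min⁻¹)
    intermediate C → side product B (k = 0.00465 min⁻¹)
    reagent + intermediate A → side product A (k = 0.00207 L mol⁻¹ min⁻¹)

In the neighbour flask charged with 2.80 equiv of reagent, the end share of 6.50% and that flask's target of 76.1% give 5.29% of side product A. The computed neighbour has a share of 6.29% and 5.11% of side product A.

(The readings are calculated for substances that don't exist; the scatter is artificial.)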